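**Plan**

1. Numbering (kaurane): ring A = C1–C5, C10 (C6 = CH2OH on C5); δ-lactone = C10–C20–O–C7(=O)–C8–C9; ring C = C8, C9, C11–C14; ring D = C8, C14, C13, C16, C15; C17 on C16. The enabling feature: C8 is α to the lactone carbonyl and C15, C16, C17 carry three contiguous oxygens, which is the pattern of a lactone-enolate aldol adduct of an α,β-epoxy aldehyde.
2. Retrosynthesis: C1=O (allylic oxidation) and C17–OH (epoxide opening) go first; then C8–C15 (aldol, ring D); the C16–C17 epoxide (Sharpless); C8–C14 (enolate alkylation, ring C) and C9–C11 (conjugate addition), which separates chain 22 from spiro lactone 12; in 12 the lactone C–O bond, C10–C9 (Michael), C10–C20 (formylation) and C5–C6 (vinyl addition).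
3. Forward: ring A from 4,4-dimethylcyclohexenone → spiro δ-lactone → unsaturated lactone 12 (steps 1–8); chain 22 from (R)-paraconic acid (steps 9–15); C9–C11 union, ring C, epoxy aldehyde, ring D, end game (steps 16–24).
4. Stereochemistry: C5 from a Rh/(R)-BINAP conjugate vinylation; C10 from a Michael addition anti to C5; C1 (auxiliary, erased in step 24) from hydroxyl-directed hydride delivery; C9 from organocopper addition anti to the C5 side; C13 from (R)-paraconic acid; C16 from Sharpless epoxidation; C8 and C15 from the aldol.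

Key step: step 21

Assumption: C8 of 26–29 is drawn as the cis-fused epimer expected from step 17; either epimer serves, because step 21 enolises C8.

**Step 1**
Reactants: 1 4,4-dimethylcyclohex-2-en-1-one
Product: 2 4,4-dimethylcyclohexa-2,5-dien-1-one
Conditions: DDQ, dioxane, reflux
Reagents that add atoms: none
Why: DDQ dehydrogenation of an enone through its dienol is the standard route to 4,4-disubstituted cyclohexadienones, and the quaternary C4 blocks aromatisation.

**Step 2**
Reactants: 2 4,4-dimethylcyclohexa-2,5-dien-1-one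
Product: 3 (5R)-5-ethenyl-4,4-dimethylcyclohex-2-en-1-one
Conditions: [Rh(cod)2]BF4 (3 mol %), (R)-BINAP, CH2=CHBF3K (1.1 equiv), Et3N, toluene/H2O, 40 °C
Reagents that add atoms: potassium vinyltrifluoroborate, [K+].C=C[B-](F)(F)F
Why: Hayashi–Miyaura conjugate addition of an alkenylboron reagent desymmetrises the dienone; the (R)-BINAP–Rh–vinyl species should set C5 as R (by analogy with 2-cyclohexenone, where (S)-BINAP gives the (S)-adducts), and the limiting boron reagent plus the more congested mono-adduct should hold the reaction at one addition.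

**Step 3**
Reactants: 3 (5R)-5-ethenyl-4,4-dimethylcyclohex-2-en-1-one
Product: 4 (5R,6Z)-5-ethenyl-6-(hydroxymethylidene)-4,4-dimethylcyclohex-2-en-1-one
Conditions: NaH, HCO2Et, THF, 0 → 23 °C; 1 M HCl work-up
Reagents that add atoms: ethyl formate, CCOC=O
Why: Claisen-type formylation at the only enolisable position (the γ-carbon is quaternary) activates the future C10 and brings in C20 at the aldehyde level.

**Step 4**
Reactants: 4 (5R,6Z)-5-ethenyl-6-(hydroxymethylidene)-4,4-dimethylcyclohex-2-en-1-one; 5 methyl acrylate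
Product: 6 methyl 3-[(1S,6R)-6-ethenyl-1-formyl-5,5-dimethyl-2-oxocyclohex-3-en-1-yl]propanoate
Conditions: DBU (0.2 equiv), MeCN, 0 → 23 °C
Reagents that add atoms: none
Why: Michael addition of a 2-formyl ketone to an acrylate; the acrylate should approach the planar C10 anti to the adjacent pseudoaxial vinyl group, so that C9 ends trans to C6 and the quaternary C10 is set.

**Step 5**
Reactants: 6 methyl 3-[(1S,6R)-6-ethenyl-1-formyl-5,5-dimethyl-2-oxocyclohex-3-en-1-yl]propanoate
Product: 7 methyl 3-[(1S,6R)-1,6-diformyl-5,5-dimethyl-2-oxocyclohex-3-en-1-yl]propanoate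
Conditions: O3, CH2Cl2, −78 °C; Me2S; used at once
Reagents that add atoms: ozone, [O-][O+]=O
Why: Ozonolysis with reductive work-up; the electron-poor, neopentyl-flanked enone C2=C3 bond reacts far more slowly than the vinyl group, so only C6 is unveiled.

**Step 6**
Reactants: 7 methyl 3-[(1S,6R)-1,6-diformyl-5,5-dimethyl-2-oxocyclohex-3-en-1-yl]propanoate
Product: 9 (6S,7R,11R)-7-hydroxy-11-(hydroxymethyl)-10,10-dimethyl-2-oxaspiro[5.5]undec-8-en-3-one, via triol ester 8 (not isolated)
Conditions: Me4NBH(OAc)3, MeCN/AcOH, −20 → 23 °C; then p-TsOH·H2O (cat.), CH2Cl2, 23 °C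
Reagents that add atoms: none
Why: Triacetoxyborohydride reduces both aldehydes, and the C20-bound borohydride then delivers hydride to the C1 ketone from the C20 face (Evans–Saksena reduction), placing the C1 hydroxyl cis to C9; the primary C20 hydroxyl then closes the δ-lactone in preference to the flanked secondary C1 hydroxyl (acid-catalysed lactonisation).

**Step 7**
Reactants: 9 (6S,7R,11R)-7-hydroxy-11-(hydroxymethyl)-10,10-dimethyl-2-oxaspiro[5.5]undec-8-en-3-one
Product: 10 (6S,7R,11R)-7-[(tert-butyldimethylsilyl)oxy]-11-{[(tert-butyldimethylsilyl)oxy]methyl}-10,10-dimethyl-2-oxaspiro[5.5]undec-8-en-3-one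
Conditions: TBSOTf, 2,6-lutidine, CH2Cl2, −78 → 0 °C
Reagents that add atoms: tert-butyldimethylsilyl trifluoromethanesulfonate, CC(C)(C)[Si](C)(C)OS(=O)(=O)C(F)(F)F
Why: Silyl triflate silylation protects the primary and the hindered secondary allylic hydroxyl in one operation and locks the lactone against translactonisation.

**Step 8**
Reactants: 10 (6S,7R,11R)-7-[(tert-butyldimethylsilyl)oxy]-11-{[(tert-butyldimethylsilyl)oxy]methyl}-10,10-dimethyl-2-oxaspiro[5.5]undec-8-en-3-one
Product: 12 (6S,7R,11R)-7-[(tert-butyldimethylsilyl)oxy]-11-{[(tert-butyldimethylsilyl)oxy]methyl}-10,10-dimethyl-2-oxaspiro[5.5]undeca-4,8-dien-3-one, via selenide 11 (not isolated)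
Conditions: LiN(i-Pr)2, THF, −78 °C; PhSeBr; then H2O2, pyridine, CH2Cl2, 0 → 23 °C
Reagents that add atoms: none
Why: α-Selenenylation of the lactone enolate followed by selenoxide syn-elimination, which can only run towards C9, gives the α,β-unsaturated δ-lactone.

**Step 9**
Reactants: 13 (R)-paraconic acid [(3R)-5-oxotetrahydrofuran-3-carboxylic acid]
Product: 15 (4R)-4-(2-diazoacetyl)dihydrofuran-2(3H)-one, via acid chloride 14 (not isolated)
Conditions: (COCl)2, DMF (cat.), CH2Cl2, 0 → 23 °C; then Me3SiCHN2, MeCN/THF, 0 °C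
Reagents that add atoms: (trimethylsilyl)diazomethane, C[Si](C)(C)C=[N+]=[N-]
Why: Acid chloride formation and acylation of the diazoalkane (first half of an Arndt–Eistert sequence) run without base, so the C13 stereocentre next to the acyl group is not enolised.

**Step 10**
Reactants: 15 (4R)-4-(2-diazoacetyl)dihydrofuran-2(3H)-one
Product: 16 (4R)-4-{2-[(4-methoxybenzyl)oxy]acetyl}dihydrofuran-2(3H)-one
Conditions: Rh2(OAc)4 (1 mol %), 4-methoxybenzyl alcohol, CH2Cl2, 23 °C
Reagents that add atoms: 4-methoxybenzyl alcohol, COc1ccc(CO)cc1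
Why: Rhodium-carbenoid O–H insertion of an α-diazoketone into an alcohol installs the protected C15 oxygen and is faster than C–H insertion or arene cyclopropanation.

**Step 11**
Reactants: 16 (4R)-4-{2-[(4-methoxybenzyl)oxy]acetyl}dihydrofuran-2(3H)-one
Product: 17 (4S)-4-{3-[(4-methoxybenzyl)oxy]prop-1-en-2-yl}dihydrofuran-2(3H)-one
Conditions: Zn, CH2Br2, TiCl4, THF/CH2Cl2, 0 → 23 °C
Reagents that add atoms: dibromomethane, BrCBr
Why: Lombardo methylenation is non-basic, so the epimerisable C13 next to the ketone is preserved and the lactone carbonyl is left alone; it adds C17 (the descriptor changes only through priorities).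

**Step 12**
Reactants: 17 (4S)-4-{3-[(4-methoxybenzyl)oxy]prop-1-en-2-yl}dihydrofuran-2(3H)-one
Product: 18 (3S)-3-(hydroxymethyl)-N-methoxy-4-{[(4-methoxybenzyl)oxy]methyl}-N-methylpent-4-enamide
Conditions: MeNH(OMe)·HCl, i-PrMgCl, THF, −20 → 0 °C; used crude
Reagents that add atoms: N,O-dimethylhydroxylamine hydrochloride, CNOC.Cl
Why: Aminolysis of the γ-lactone by the magnesium amide (Weinreb amide formation) opens the ring and so tells C11 (amide) from C14 (free alcohol).

**Step 13**
Reactants: 18 (3S)-3-(hydroxymethyl)-N-methoxy-4-{[(4-methoxybenzyl)oxy]methyl}-N-methylpent-4-enamide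
Product: 19 (3S)-3-(chloromethyl)-N-methoxy-4-{[(4-methoxybenzyl)oxy]methyl}-N-methylpent-4-enamide
Conditions: PPh3, N-chlorosuccinimide, CH2Cl2, 0 → 23 °C
Reagents that add atoms: N-chlorosuccinimide, O=C1CCC(=O)N1Cl
Why: Appel-type chlorination turns the C14 hydroxyl into the chloride that later closes ring C, before the hydroxy amide can relactonise.

**Step 14**
Reactants: 19 (3S)-3-(chloromethyl)-N-methoxy-4-{[(4-methoxybenzyl)oxy]methyl}-N-methylpent-4-enamide
Product: 21 (3S)-3-(chloromethyl)-4-{[(4-methoxybenzyl)oxy]methyl}pent-4-en-1-ol, via aldehyde 20 (not isolated)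
Conditions: i-Bu2AlH, THF, −78 °C; aqueous work-up; then NaBH4, MeOH, 0 °C
Reagents that add atoms: none
Why: Weinreb amide reduction stops at the aldehyde through the chelated intermediate and borohydride then gives the C11 alcohol; neither reagent touches the alkyl chloride.

**Step 15**
Reactants: 21 (3S)-3-(chloromethyl)-4-{[(4-methoxybenzyl)oxy]methyl}pent-4-en-1-ol
Product: 22 1-({[(3S)-5-bromo-3-(chloromethyl)-2-methylidenepentyl]oxy}methyl)-4-methoxybenzene
Conditions: CBr4, PPh3, CH2Cl2, 0 °C
Reagents that add atoms: tetrabromomethane, BrC(Br)(Br)Br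
Why: Appel bromination gives the primary bromide, the only carbon–halogen bond that inserts magnesium in the next step.

**Step 16**
Reactants: 22 1-({[(3S)-5-bromo-3-(chloromethyl)-2-methylidenepentyl]oxy}methyl)-4-methoxybenzene; 12 (6S,7R,11R)-7-[(tert-butyldimethylsilyl)oxy]-11-{[(tert-butyldimethylsilyl)oxy]methyl}-10,10-dimethyl-2-oxaspiro[5.5]undeca-4,8-dien-3-one
Product: 25 conjugate adduct (lactone 10 carrying the chain of 22 at C9), via Grignard reagent 23 (not isolated), via silyl ketene acetal 24 (not isolated)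
Conditions: 22, Mg, THF, 23 °C; then 12, CuBr·SMe2 (20 mol %), Me3SiCl, DMPU, THF, −78 → −30 °C; aq. citric acid
Reagents that add atoms: none
Why: Copper-catalysed, Me3SiCl-accelerated conjugate addition of a Grignard reagent to an α,β-unsaturated lactone; magnesium inserts into C–Br and not C–Cl, and the nucleophile should reach C9 from the face flanked only by H1 (C1–OSi pseudoaxial), anti to the equatorial C5–CH2OSi group and the C4 methyls, which sets C9.

**Step 17**
Reactants: 25 conjugate adduct
Product: 26 tricyclic lactone (rings A and C plus lactone) with the 3-[(4-methoxybenzyl)oxy]prop-1-en-2-yl group on C13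
Conditions: KN(SiMe3)2, THF/DMPU, −78 → 23 °C
Reagents that add atoms: none
Why: Intramolecular alkylation of the lactone enolate by the primary chloride (6-exo-tet) forms C8–C14 and ring C; the C8 configuration formed is of no consequence.

**Step 18**
Reactants: 26 tricyclic lactone 4-methoxybenzyl ether
Product: 27 tricyclic allylic alcohol (C15–OH, C16=C17)
Conditions: DDQ, CH2Cl2/pH 7 buffer, 0 °C
Reagents that add atoms: none
Why: Oxidative cleavage of the 4-methoxybenzyl ether by DDQ leaves the silyl ethers, the lactone and both alkenes untouched.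

**Step 19**
Reactants: 27 tricyclic allylic alcohol
Product: 28 tricyclic epoxy alcohol (C16–C17 epoxide, C15–OH)
Conditions: Ti(OiPr)4 (10 mol %), L-(+)-diisopropyl tartrate (12 mol %), t-BuOOH, 4 Å MS, CH2Cl2, −20 °C
Reagents that add atoms: tert-butyl hydroperoxide, CC(C)(C)OO
Why: Sharpless asymmetric epoxidation of a 2-substituted allylic alcohol; the L-(+)-tartrate catalyst should deliver oxygen to the face that gives the (S)-2-substituted glycidol, which is the C16 configuration of the target, under reagent control, and the ring A alkene (no free allylic hydroxyl) does not react.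

**Step 20**
Reactants: 28 tricyclic epoxy alcohol
Product: 29 tricyclic epoxy aldehyde (C15 aldehyde on the C16–C17 epoxide, C1 and C6 as silyl ethers)
Conditions: Dess–Martin periodinane, pyridine, CH2Cl2, 0 → 23 °C; used at once
Reagents that add atoms: none
Why: Dess–Martin oxidation gives the α,β-epoxy aldehyde, which has no α-hydrogen and so can neither epimerise nor enolise.

**Step 21**
Reactants: 29 tricyclic epoxy aldehyde
Product: 30 tetracyclic lactone with C15 hydroxyl and C16–C17 spiro epoxide
Conditions: KN(SiMe3)2, 18-crown-6, THF (0.005 M), −78 °C; AcOH, −78 °C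
Reagents that add atoms: none
Why: KN(SiMe3)2 removes the only acidic proton, C8–H (the epoxy aldehyde has no α-hydrogen), and the lactone enolate adds to the C15 aldehyde in an intramolecular aldol addition, the closest known reaction types being ester and lactone enolate–aldehyde aldol cyclisations and enolate additions to α,β-epoxy aldehydes. Ring D (C8, C14, C13, C16, C15) closes in the 5-(enolexo)-exo-trig mode from the ring C chair in which the C13–C16 and C9–C10 bonds are axial, which makes C8 the quaternary bridgehead of the bicyclo[3.2.1]octane. C8 is controlled by the tether, since C15 is held on C13 and can reach only the enolate face syn to C16. C15 is controlled by an open transition state of the crown-separated potassium enolate, in which the aldehyde C=O lies anti to the C16–O bond of the epoxide (Cornforth model) and away from the enolate oxygen, so the new hydroxyl should end endo and trans to the C16 oxygen; a metal-bridged closed transition state would give the epimer, which is why lithium is avoided. The step needs chemoselectivity for the aldehyde over the epoxide carbon C17 and a single enolisable site, and the substrate provides both (the aldehyde is far more electrophilic at −78 °C, C16 is quaternary and ring A has no acidic hydrogen). The cold AcOH quench stops retro-aldol cleavage and Payne rearrangement of the aldolate.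

**Step 22**
Reactants: 30 tetracyclic epoxy alcohol
Product: 32 bis-silyl 15,16,17-triol lactone, via sodium carboxylate 31 (not isolated)
Conditions: NaOH (1 M), t-BuOH/H2O, 23 → 70 °C; then HCl to pH 3, 23 °C
Reagents that add atoms: sodium hydroxide, [Na+].[OH-]
Why: Hydroxide opens the terminal epoxide at the primary C17 (SN2 under Payne-rearrangement conditions, where attack at the primary carbon is the fastest exit), which keeps the C16–O bond and its configuration; the lactone is saponified first at 23 °C and closes again on acidification because only the C20 hydroxyl can reach C7.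

**Step 23**
Reactants: 32 bis-silyl triol lactone
Product: 33 pentaol (C1, C6, C15, C16, C17 hydroxyls)
Conditions: HF·pyridine, THF/pyridine, 0 → 23 °C
Reagents that add atoms: none
Why: Fluoride-mediated desilylation removes both silyl ethers in one operation without touching the lactone or the triol.

**Step 24**
Reactants: 33 pentaol
Product: 34 CNP0546915.1
Conditions: MnO2, acetone, 23 °C
Reagents that add atoms: none
Why: MnO2 oxidises only the allylic C1 alcohol to the enone and leaves the saturated primary, secondary and tertiary hydroxyls.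

**Compound list**

1 | 4,4-dimethylcyclohex-2-en-1-one | CC1(C)CCC(=O)C=C1 | starting material
2 | 4,4-dimethylcyclohexa-2,5-dien-1-one | CC1(C)C=CC(=O)C=C1 | intermediate
3 | (5R)-5-ethenyl-4,4-dimethylcyclohex-2-en-1-one | CC1(C)C=CC(=O)C[C@@H]1C=C | intermediate
4 | (5R,6Z)-5-ethenyl-6-(hydroxymethylidene)-4,4-dimethylcyclohex-2-en-1-one (enol form of the 6-formyl ketone) | CC1(C)C=CC(=O)/C(=C\O)[C@@H]1C=C | intermediate
5 | methyl acrylate | C=CC(=O)OC | starting material
6 | methyl 3-[(1S,6R)-6-ethenyl-1-formyl-5,5-dimethyl-2-oxocyclohex-3-en-1-yl]propanoate | CC1(C)C=CC(=O)[C@](CCC(=O)OC)(C=O)[C@@H]1C=C | intermediate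
7 | methyl 3-[(1S,6R)-1,6-diformyl-5,5-dimethyl-2-oxocyclohex-3-en-1-yl]propanoate | CC1(C)C=CC(=O)[C@](CCC(=O)OC)(C=O)[C@@H]1C=O | intermediate
8 | methyl 3-[(1S,2R,6R)-2-hydroxy-1,6-bis(hydroxymethyl)-5,5-dimethylcyclohex-3-en-1-yl]propanoate (triol ester) | CC1(C)C=C[C@@H](O)[C@](CCC(=O)OC)(CO)[C@@H]1CO | intermediate
9 | (6S,7R,11R)-7-hydroxy-11-(hydroxymethyl)-10,10-dimethyl-2-oxaspiro[5.5]undec-8-en-3-one (C1–OH cis to C9, C6 cis to C20) | CC1(C)C=C[C@@H](O)[C@]2(COC(=O)CC2)[C@@H]1CO | intermediate
10 | (6S,7R,11R)-7-[(tert-butyldimethylsilyl)oxy]-11-{[(tert-butyldimethylsilyl)oxy]methyl}-10,10-dimethyl-2-oxaspiro[5.5]undec-8-en-3-one | CC1(C)C=C[C@@H](O[Si](C)(C)C(C)(C)C)[C@]2(COC(=O)CC2)[C@@H]1CO[Si](C)(C)C(C)(C)C | intermediate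
11 | 4-(phenylselanyl) derivative of 10 (selenide at C8, both epimers) | CC1(C)C=C[C@@H](O[Si](C)(C)C(C)(C)C)[C@]2(COC(=O)C([Se]c3ccccc3)C2)[C@@H]1CO[Si](C)(C)C(C)(C)C | intermediate
12 | (6S,7R,11R)-7-[(tert-butyldimethylsilyl)oxy]-11-{[(tert-butyldimethylsilyl)oxy]methyl}-10,10-dimethyl-2-oxaspiro[5.5]undeca-4,8-dien-3-one | CC1(C)C=C[C@@H](O[Si](C)(C)C(C)(C)C)[C@]2(COC(=O)C=C2)[C@@H]1CO[Si](C)(C)C(C)(C)C | intermediate
13 | (R)-paraconic acid, (3R)-5-oxotetrahydrofuran-3-carboxylic acid | O=C1C[C@H](CO1)C(=O)O | starting material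
14 | (3R)-5-oxotetrahydrofuran-3-carbonyl chloride | O=C1C[C@H](CO1)C(=O)Cl | intermediate
15 | (4R)-4-(2-diazoacetyl)dihydrofuran-2(3H)-one | O=C1C[C@H](CO1)C(=O)C=[N+]=[N-] | intermediate
16 | (4R)-4-{2-[(4-methoxybenzyl)oxy]acetyl}dihydrofuran-2(3H)-one | O=C1C[C@H](CO1)C(=O)COCc2ccc(OC)cc2 | intermediate
17 | (4S)-4-{3-[(4-methoxybenzyl)oxy]prop-1-en-2-yl}dihydrofuran-2(3H)-one | O=C1C[C@H](CO1)C(=C)COCc2ccc(OC)cc2 | intermediate
18 | (3S)-3-(hydroxymethyl)-N-methoxy-4-{[(4-methoxybenzyl)oxy]methyl}-N-methylpent-4-enamide | CON(C)C(=O)C[C@H](CO)C(=C)COCc1ccc(OC)cc1 | intermediate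
19 | (3S)-3-(chloromethyl)-N-methoxy-4-{[(4-methoxybenzyl)oxy]methyl}-N-methylpent-4-enamide | CON(C)C(=O)C[C@H](CCl)C(=C)COCc1ccc(OC)cc1 | intermediate
20 | (3S)-3-(chloromethyl)-4-{[(4-methoxybenzyl)oxy]methyl}pent-4-enal | O=CC[C@H](CCl)C(=C)COCc1ccc(OC)cc1 | intermediate
21 | (3S)-3-(chloromethyl)-4-{[(4-methoxybenzyl)oxy]methyl}pent-4-en-1-ol | OCC[C@H](CCl)C(=C)COCc1ccc(OC)cc1 | intermediate
22 | 1-({[(3S)-5-bromo-3-(chloromethyl)-2-methylidenepentyl]oxy}methyl)-4-methoxybenzene | BrCC[C@H](CCl)C(=C)COCc1ccc(OC)cc1 | intermediate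
23 | Grignard reagent of 22 (C11–MgBr) | Br[Mg]CC[C@H](CCl)C(=C)COCc1ccc(OC)cc1 | intermediate
24 | trimethylsilyl ketene acetal of 25 (C7–OSiMe3, C7=C8) | CC1(C)C=C[C@@H](O[Si](C)(C)C(C)(C)C)[C@]2(COC(O[Si](C)(C)C)=C[C@H]2CC[C@H](CCl)C(=C)COCc3ccc(OC)cc3)[C@@H]1CO[Si](C)(C)C(C)(C)C | intermediate
25 | conjugate adduct: lactone 10 with the (3S)-3-(chloromethyl)-4-{[(4-methoxybenzyl)oxy]methyl}pent-4-en-1-yl chain on C9, new bond cis to C1 | CC1(C)C=C[C@@H](O[Si](C)(C)C(C)(C)C)[C@]2(COC(=O)C[C@H]2CC[C@H](CCl)C(=C)COCc3ccc(OC)cc3)[C@@H]1CO[Si](C)(C)C(C)(C)C | intermediate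
26 | tricyclic lactone, C13 bearing 3-[(4-methoxybenzyl)oxy]prop-1-en-2-yl, C10 and C16 trans on ring C, cis-fused at C8/C9 | CC1(C)C=C[C@@H](O[Si](C)(C)C(C)(C)C)[C@]2(COC(=O)[C@H]3C[C@@H](CC[C@@H]23)C(=C)COCc4ccc(OC)cc4)[C@@H]1CO[Si](C)(C)C(C)(C)C | intermediate
27 | tricyclic allylic alcohol (C15–OH, C16=C17) | CC1(C)C=C[C@@H](O[Si](C)(C)C(C)(C)C)[C@]2(COC(=O)[C@H]3C[C@@H](CC[C@@H]23)C(=C)CO)[C@@H]1CO[Si](C)(C)C(C)(C)C | intermediate
28 | tricyclic epoxy alcohol (C16–C17 epoxide, C16 oxygen as in the target, C15–OH) | CC1(C)C=C[C@@H](O[Si](C)(C)C(C)(C)C)[C@]2(COC(=O)[C@H]3C[C@@H](CC[C@@H]23)[C@@]4(CO4)CO)[C@@H]1CO[Si](C)(C)C(C)(C)C | intermediate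
29 | tricyclic epoxy aldehyde (key-step precursor) | CC1(C)C=C[C@@H](O[Si](C)(C)C(C)(C)C)[C@]2(COC(=O)[C@H]3C[C@@H](CC[C@@H]23)[C@@]4(CO4)C=O)[C@@H]1CO[Si](C)(C)C(C)(C)C | intermediate
30 | tetracyclic lactone, C15–OH endo and trans to the C16 epoxide oxygen (key-step product) | CC1(C)C=C[C@@H](O[Si](C)(C)C(C)(C)C)[C@]2(COC(=O)[C@@]34C[C@@H](CC[C@@H]23)[C@@]5(CO5)[C@H]4O)[C@@H]1CO[Si](C)(C)C(C)(C)C | intermediate
31 | sodium seco-carboxylate (C7 carboxylate, C20–OH, 15,16,17-triol) | CC1(C)C=C[C@@H](O[Si](C)(C)C(C)(C)C)[C@@](CO)([C@@H]2CC[C@@H]3C[C@@]2(C(=O)[O-])[C@H](O)[C@]3(O)CO)[C@@H]1CO[Si](C)(C)C(C)(C)C.[Na+] | intermediate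
32 | bis-silyl 15,16,17-triol lactone | CC1(C)C=C[C@@H](O[Si](C)(C)C(C)(C)C)[C@]2(COC(=O)[C@@]34C[C@@H](CC[C@@H]23)[C@@](O)(CO)[C@H]4O)[C@@H]1CO[Si](C)(C)C(C)(C)C | intermediate
33 | pentaol (1,6,15,16,17-pentahydroxy lactone) | CC1(C)C=C[C@@H](O)[C@]2(COC(=O)[C@@]34C[C@@H](CC[C@@H]23)[C@@](O)(CO)[C@H]4O)[C@@H]1CO | intermediate
34 | CNP0546915.1 (6,15,16,17-tetrahydroxy-1-oxo-6,7-secokaur-2-en-7,20-olide skeleton, configuration as in the SMILES) | CC1(C)C=CC(=O)[C@]2(COC(=O)[C@@]34C[C@@H](CC[C@@H]23)[C@@](O)(CO)[C@H]4O)[C@@H]1CO | target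

**Count and risks**

Total steps: 24. Longest linear sequence: 17 steps (steps 1–8 and 16–24); the chain (steps 9–15) joins at step 16.

Step 21. The closure needs ring C to flip into the chair with the C13–C16 and C9–C10 bonds axial, so it may be slow. While it is slow, facial selectivity at the aldehyde can erode towards a metal-bridged closed transition state, and retro-aldol cleavage can set in on warming. Fallback: the C15 configuration is set by hydride instead of by the aldol. From 29 the cyclisation is run with LiN(SiMe3)2 in THF at −78 °C and any epimer ratio is accepted, giving the 15-epi aldol F1 alone or mixed with 30. Dess–Martin oxidation gives the C15 ketone F2, a β-keto lactone without α-hydrogen. NaBH4/CeCl3 in MeOH/THF at −78 °C should add hydride from the exo face (the side of C14, away from C9 and C11) and so return to 30.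

Step 16. The β-carbon C9 is neopentyl, so the organocopper addition may be slow enough for the Grignard reagent to be lost to 1,2-addition at the lactone carbonyl or to homocoupling. Fallback: the C9–C11 bond is made by a radical. Bromide 22 is converted by NaI in acetone (Finkelstein) into the iodide F3, the chloride staying in place. F3 and 12 with (Me3Si)3SiH and Et3B/O2 in toluene (Giese addition) give 25 directly; the chloride and the allyl ether are inert, and the α-lactone radical is reduced by the silane. The facial bias at C9 is the same as in the main route.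

Step 2. Double addition to the cross-conjugated dienone, or weak enantioface discrimination at the hindered β-carbon, would lower yield and optical purity at the first stereocentre. Fallback: the order of dehydrogenation and addition is reversed. Enone 1 takes the same rhodium-catalysed vinylation, where no second acceptor exists, to give (3R)-3-ethenyl-4,4-dimethylcyclohexan-1-one F4. Kinetic enolisation away from the substituted side with LiN(i-Pr)2/Me3SiCl gives the silyl enol ether F5. Saegusa–Ito oxidation with Pd(OAc)2 (divalent palladium) in MeCN then gives 3.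

**Further compounds**

F1 | step 21 | 15-epi aldol (C15–OH exo, cis to the C16 epoxide oxygen) | CC1(C)C=C[C@@H](O[Si](C)(C)C(C)(C)C)[C@]2(COC(=O)[C@@]34C[C@@H](CC[C@@H]23)[C@@]5(CO5)[C@@H]4O)[C@@H]1CO[Si](C)(C)C(C)(C)C
F2 | step 21 | C15 ketone of 30 | CC1(C)C=C[C@@H](O[Si](C)(C)C(C)(C)C)[C@]2(COC(=O)[C@@]34C[C@@H](CC[C@@H]23)[C@@]5(CO5)C4=O)[C@@H]1CO[Si](C)(C)C(C)(C)C
F3 | step 16 | 1-({[(3S)-3-(chloromethyl)-5-iodo-2-methylidenepentyl]oxy}methyl)-4-methoxybenzene | ICC[C@H](CCl)C(=C)COCc1ccc(OC)cc1
F4 | step 2 | (3R)-3-ethenyl-4,4-dimethylcyclohexan-1-one | CC1(C)CCC(=O)C[C@@H]1C=C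
F5 | step 2 | {[(5R)-5-ethenyl-4,4-dimethylcyclohex-1-en-1-yl]oxy}trimethylsilane | CC1(C)CC=C(O[Si](C)(C)C)C[C@@H]1C=C
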